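**Remark on the chemistry (assumption):** 3 is written as its triketo tautomer although it should exist largely as a chelated enol; the alkene geometry of 4 is left open because both isomers interconvert and converge on 5; 10 is written as the neutral keto alcohol although it is present in the flask as its lithium salt.

## Structural features

The target is an isoflavone: a benzenoid ring A fused to a 4-pyranone ring C, with a 4-methoxyphenyl ring B on C3 of ring C. Ring A is a fully differentiated phloroglucinol (oxygen on C5, on C7 and, as the ring oxygen O1, on C8a). It carries the chain CH2–CH(OH)–C(CH3)=CH2 on C6 between the two free phenols, while C8 is unsubstituted. The only stereocentre is the carbinol carbon C2'' of that chain, (R)-configured, with no stereogenic neighbour. This secondary allylic alcohol is the fragile part: acid can ionize or dehydrate it, or let the C5 or C7 phenol add to the alkene to give fused cyclic ethers, and C2 of ring C is open to nucleophiles. The real difficulty is twofold: C6 and C8 are electronically almost alike, so late attachment of the chain meets a regiochemical problem, and the remote carbinol must be obtained as one enantiomer without a long protecting-group detour. The key step exploits the 1,3,5-oxygen pattern of ring A, which is that of a folded poly-β-carbonyl chain. C8, C8a, C4a and C5 come from the methyl group, C2, C3 and the ester carbon of a 4-pyranone that already holds ring C and ring B; C7, C6 and the whole side chain come from a γ-lactone whose ring oxygen sits on the future C2''. (C5 is therefore the ester carbon of the pyranone, not a lactone carbon.) Because O1 stands where a third chain carbonyl would be, the chain can fold in one way only, and because C2'' is γ to the lactone carbonyl it is never enolizable.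

## Logic of the disconnections

**11 ⇒ 5 + 9 (through 10).** The ring A bonds C7–C8 and C5–C6 are cut. These are the two bonds that a Claisen acylation and a Dieckmann closure make, and cutting them removes ring A, separates the chiral chain from the heterocycle and needs no protecting group. The gain is a convergent union of a 16-carbon and a 7-carbon fragment. The forward step demands that the methyl group of 5 is metalated and acylated by 9 before base attacks the ring CH of 5 or enolizes 9, and that 10 is deprotonated a second time so that carbon, not oxygen, closes the ring.

**5 ⇒ 3 (through 4).** The one-carbon unit of the pyranone (the ring CH) is removed by cutting its bonds to the ring oxygen and to the aryl-bearing carbon. That carbon is at the formyl oxidation level and sits between a benzylic methylene and an enol oxygen, exactly as in the classical closure of deoxybenzoins to isoflavones. The gain is an acyclic tricarbonyl compound. The forward step demands condensation at the benzylic methylene and not at the acetyl methyl, and no O-alkylation of the acidic enol.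

**3 ⇒ 1 + 2.** The bond between the central carbon and the arylacetyl carbonyl is cut, giving two commercial materials. The forward step demands C- rather than O-acylation and a single acylation.

**9 ⇒ 8.** The C=CH2 bond is cut to a methyl ketone. The forward step demands a methylenation that is non-basic, because the stereocentre is α to the ketone and carries an acyloxy group, and that leaves the lactone alone.

**8 ⇒ 7 ⇒ 6.** The CO–CH3 bond is cut back to an acyl chloride and then to the chiral-pool acid, whose stereocentre becomes C2'' of 11 without ever being broken. The forward steps demand mono-addition of a methyl nucleophile in the presence of a lactone and the absence of base that could form a ketene from 7.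

## Other disconnections considered

**Alternative 1:** The cut is at the two C–O bonds of an epoxide spanning C2''–C3''. In the forward sense the (E)-allylic alcohol A1 is epoxidized with Ti(OiPr)4, D-(−)-diethyl tartrate and t-BuOOH to the (2R,3R)-epoxy alcohol A2. The primary hydroxyl of A2 is then turned into an iodide, zinc-induced reductive opening unveils the secondary allylic alcohol with retention at C2'', and the two acetals are removed.
- In its favour: this epoxidation of (E)-trisubstituted allylic alcohols is among the most dependable enantioselective reactions, and every later operation has direct precedent. On mechanistic certainty it is the better plan, and it is also better in that either enantiomer is available by choice of tartrate.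
- Against it here: A1 presupposes a C6-prenylated, doubly protected isoflavone, so the C6/C8 problem is left unsolved by the key step. The allylic oxidation with SeO2 that leads to A1 is rarely clean. The final acidic acetal cleavage exposes the allylic alcohol, flanked by two phenols, to cyclization.
- Comparison: structurally it decorates a finished isoflavone, while the chosen plan builds ring A around the imported stereocentre. Mechanistically it uses catalyst control versus retention of a chiral-pool centre, and the two should be equal in stereochemical fidelity. In step economy the chosen plan is clearly ahead (6 steps against well over 10).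

**Alternative 2:** The cut is at C4a–C8a of ring A at the chalcone stage. In the forward sense the polyenolate of the triketo ester A3 folds so that chain carbon C6 attacks the ester carbon and gives the trihydroxychalcone A4.
- In its favour: it is biomimetic, uses cheap materials, and ring A emerges symmetric, so closure of the oxygen heterocycle has no regiochemical issue. Open-chain Claisen folding of triketo esters has closer precedent than the templated variant, and on that point it is the better plan.
- Against it here: A4 has neither the isoflavone skeleton nor the side chain nor the stereocentre. Selective phenol protection, an oxidative 1,2-aryl shift (Tl(NO3)3 or PhI(OAc)2), C6-selective attachment of five carbons and enantioselective oxygenation would all still lie ahead. A3 itself can also fold by the aldol mode or lactonize to a pyranone.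
- Comparison: both plans make ring A by Claisen condensation and are equals in concept. In the chosen plan the pyranone holds the chain in the productive fold and excludes the aldol mode, and the same step brings in the side chain and the stereocentre. The alternative's key step forms one bond and postpones every hard problem, so its step economy is far worse.

**Alternative 3:** The cut is at C4–C4a of ring C. In the forward sense the activated (Z)-aryloxyacrylic acid A5 acylates an ortho carbon of its aryloxy ring and gives the fully protected isoflavone A6.
- In its favour: the aryloxy ring of A5 has a twofold axis through C1 and C4, so both ortho carbons are equivalent and the C6 regiochemistry is guaranteed; on regiocontrol it equals the chosen plan. Intramolecular acylation of so electron-rich an arene is well-established chromone chemistry, and on precedent it is the better plan.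
- Against it here: A5 needs a differentially protected phloroglucinol, an aryl-metal coupling with a chiral electrophile, silylation, unmasking of one phenol and a geometry-defined enol ether, which is a long linear sequence. The electrophilic, acid-releasing activation threatens the two acetals, the allylic silyl ether and the 1,1-disubstituted alkene. Three protecting groups must then be removed, two of them with acid.
- Comparison: both plans fix C6 by connectivity (symmetry there, a template here). The alternative works by electrophilic substitution under acidic conditions, the chosen plan by anionic condensation under basic conditions, which suits the acid-labile side chain better. In step economy and protecting-group count the chosen plan is ahead; in reliability of the key step the alternative is ahead.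

Key step: step 6

## Route

Step 1
Reactants: 1 ethyl acetoacetate; 2 4-methoxyphenylacetyl chloride
Product: 3 ethyl 2-acetyl-4-(4-methoxyphenyl)-3-oxobutanoate
Conditions: MgCl2 (1.0 equiv), pyridine (2.0 equiv), CH2Cl2, 0 °C; 2 added slowly, 0 °C → rt; 1 M HCl work-up
Reagents that add atoms: none
Why: C-acylation of a β-keto ester through its magnesium chelate (Rathke conditions); chelation directs the acyl chloride to carbon, and the product stays bound as a magnesium enolate, which should stop a second acylation, while slow addition keeps ketene formation from 2 low.

Step 2
Reactants: 3 ethyl 2-acetyl-4-(4-methoxyphenyl)-3-oxobutanoate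
Product: 5 ethyl 5-(4-methoxyphenyl)-2-methyl-4-oxo-4H-pyran-3-carboxylate, via enaminone 4 (not isolated)
Conditions: Me2NCH(OMe)2 (1.3 equiv), toluene, 60 °C; then AcOH, 80 °C
Reagents that add atoms: N,N-dimethylformamide dimethyl acetal, COC(OC)N(C)C
Why: Aminomethylenation of the benzylic α-methylene followed by addition–elimination of the acetyl enol oxygen at the enaminone carbon with loss of Me2NH, the sequence that converts 2-hydroxydeoxybenzoins into isoflavones and acidic 2-acyl-1,3-dicarbonyl enols into 4-pyranones; the central carbon has a single hydrogen and cannot be aminomethylenated, and the benzylic CH2 is more acidic than the acetyl CH3.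

Step 3
Reactants: 6 (R)-5-oxotetrahydrofuran-2-carboxylic acid
Product: 7 (R)-5-oxotetrahydrofuran-2-carbonyl chloride
Conditions: (COCl)2 (1.2 equiv), DMF (cat.), CH2Cl2, 0 °C → rt; volatiles removed
Reagents that add atoms: oxalyl chloride, ClC(=O)C(=O)Cl
Why: Acid chloride formation through the chloroiminium species from DMF; no base is present, so the stereocentre α to the acyl chloride cannot be lost through a ketene, and the lactone is inert.

Step 4
Reactants: 7 (R)-5-oxotetrahydrofuran-2-carbonyl chloride
Product: 8 (R)-5-acetyldihydrofuran-2(3H)-one
Conditions: MeMgBr (1.05 equiv), CuI (5 mol %), THF, −78 °C; cold quench with 1 M HCl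
Reagents that add atoms: methylmagnesium bromide, C[Mg]Br
Why: Copper-catalysed acylation of a Grignard reagent by an acid chloride (ketone synthesis); at −78 °C the acyl chloride should react far faster than the lactone or the product ketone, and the cold acidic quench protects the α-oxygenated stereocentre.

Step 5
Reactants: 8 (R)-5-acetyldihydrofuran-2(3H)-one
Product: 9 (R)-5-(prop-1-en-2-yl)dihydrofuran-2(3H)-one
Conditions: Zn, CH2Br2, TiCl4, THF/CH2Cl2, 0 °C → rt
Reagents that add atoms: dibromomethane, BrCBr
Why: Takai–Lombardo methylenation; the non-basic zinc/titanium methylene reagent olefinates ketones but not lactones and is the standard choice for ketones with an epimerizable α-stereocentre, so the (R)-configured C–O bond should be carried over unchanged.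

Step 6
Reactants: 5 ethyl 5-(4-methoxyphenyl)-2-methyl-4-oxo-4H-pyran-3-carboxylate; 9 (R)-5-(prop-1-en-2-yl)dihydrofuran-2(3H)-one
Product: 11 5,7-dihydroxy-6-[(2R)-2-hydroxy-3-methylbut-3-en-1-yl]-3-(4-methoxyphenyl)-4H-chromen-4-one, via ring-opened keto alcohol 10 (not isolated)
Conditions: LiN(iPr)2 (1.05 equiv), THF, −78 °C, 5 added to the base; 9 (1.05 equiv), −78 → −30 °C; LiN(iPr)2 (2.5 equiv, slow addition), −78 → 0 °C; 1 M HCl to pH 4–5, 0 °C
Reagents that add atoms: none
Why: Proposed new method: LiN(iPr)2 removes a proton from the 2-methyl group of 5 (vinylogous to both the ring ketone and the ester), the dienolate attacks the lactone carbonyl of 9 through its terminal carbon and opens the ring to the alkoxide–ketone 10 (C7–C8), and 10 is at once deprotonated at C8, which is why the remaining base is added only after the acylation so that free amide does not enolize the lactone. The second charge of base should generate the C8/C6 dianion (a β-dicarbonyl dianion of the Hauser–Harris type), whose C6 terminus attacks the ester carbonyl in a 6-exo-trig Dieckmann closure (C5–C6); ethoxide leaves, enolization gives the aromatic 5,7-diolate of ring A, and mild acid liberates 11. The closest known reactions are the acylation of laterally metalated 2-methyl-4-pyranones and chromones by esters and the tandem Claisen–Dieckmann annulation of ortho-toluate anions with esters or lactones to 1,3-dihydroxyarenes; new here are the pyranone as the toluate equivalent and a lactone as acyl donor in the same flask. No stereocentre is formed: C2'' is γ to the lactone carbonyl, is never α to a carbonyl at any stage and keeps its C–O bond, so the (R) configuration is retained. The regiochemistry of ring A is fixed by connectivity, because O1 occupies the place of a third chain carbonyl and the chain can close only from C6 onto the ester carbon C5. The chemoselectivity needed, deprotonation of the methyl group rather than addition of amide to the ring CH of 5, is secured by the hindered base, inverse addition at −78 °C and the high acidity of the doubly activated methyl group, and closure through carbon rather than oxygen is favoured by the dianion, whose carbon terminus is its most nucleophilic site.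

## Compound list

1 | ethyl acetoacetate | CCOC(=O)CC(C)=O | starting material
2 | 4-methoxyphenylacetyl chloride | COc1ccc(CC(=O)Cl)cc1 | starting material
3 | ethyl 2-acetyl-4-(4-methoxyphenyl)-3-oxobutanoate | CCOC(=O)C(C(C)=O)C(=O)Cc1ccc(OC)cc1 | intermediate
4 | ethyl 2-acetyl-5-(dimethylamino)-4-(4-methoxyphenyl)-3-oxopent-4-enoate (enaminone, geometry open) | CCOC(=O)C(C(C)=O)C(=O)C(=CN(C)C)c1ccc(OC)cc1 | intermediate (not isolated)
5 | ethyl 5-(4-methoxyphenyl)-2-methyl-4-oxo-4H-pyran-3-carboxylate | CCOC(=O)c1c(C)occ(-c2ccc(OC)cc2)c1=O | intermediate
6 | (R)-5-oxotetrahydrofuran-2-carboxylic acid | OC(=O)[C@H]1CCC(=O)O1 | starting material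
7 | (R)-5-oxotetrahydrofuran-2-carbonyl chloride | ClC(=O)[C@H]1CCC(=O)O1 | intermediate
8 | (R)-5-acetyldihydrofuran-2(3H)-one | CC(=O)[C@H]1CCC(=O)O1 | intermediate
9 | (R)-5-(prop-1-en-2-yl)dihydrofuran-2(3H)-one | C=C(C)[C@H]1CCC(=O)O1 | intermediate
10 | ethyl 2-[(5R)-5-hydroxy-6-methyl-2-oxohept-6-en-1-yl]-5-(4-methoxyphenyl)-4-oxo-4H-pyran-3-carboxylate | CCOC(=O)c1c(CC(=O)CC[C@@H](O)C(C)=C)occ(-c2ccc(OC)cc2)c1=O | intermediate (not isolated)
11 | 5,7-dihydroxy-6-[(2R)-2-hydroxy-3-methylbut-3-en-1-yl]-3-(4-methoxyphenyl)-4H-chromen-4-one | C=C(C)[C@H](O)Cc1c(O)cc2occ(-c3ccc(OC)cc3)c(=O)c2c1O | target

## Step count and least certain steps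

Total step count: 6 (two for 5, three for 9, one convergent key step).
Longest linear sequence: 4 steps (6 → 7 → 8 → 9 → 11).

**Step 6 (key step, proposed new method).**
- What may go wrong: acylation may stall because a stabilized dienolate meets a weakly electrophilic, enolizable lactone, so that proton transfer to the lactone and its self-condensation overtake C–C bond formation. The ring may close through oxygen (enol lactonization) instead of carbon. Amide or liberated ethoxide may add to the ring CH of the pyranone or chromone and open it.
- Fallback (sets out from 9 and 5, returns at 11; each operation is a standard reaction class): 9 is opened with MeNH(OMe)·HCl/AlMe3 to the hydroxy Weinreb amide (4R)-4-hydroxy-N-methoxy-N,5-dimethylhex-5-enamide F1, which is silylated at once (TBSCl, imidazole) to the silyl ether (4R)-4-[(tert-butyldimethylsilyl)oxy]-N-methoxy-N,5-dimethylhex-5-enamide F2. The lithium dienolate of 5 (LiN(iPr)2, 1.05 equiv, −78 °C) is acylated by F2; the chelated tetrahedral adduct persists until work-up, so no second equivalent of dienolate is consumed. This gives the isolated keto ester ethyl 2-{(5R)-5-[(tert-butyldimethylsilyl)oxy]-6-methyl-2-oxohept-6-en-1-yl}-5-(4-methoxyphenyl)-4-oxo-4H-pyran-3-carboxylate F3. F3 is closed in a separate Dieckmann condensation through its dianion (LiN(iPr)2, 2.2 equiv, THF, −78 → 0 °C) to the silyl-protected isoflavone 6-{(2R)-2-[(tert-butyldimethylsilyl)oxy]-3-methylbut-3-en-1-yl}-5,7-dihydroxy-3-(4-methoxyphenyl)-4H-chromen-4-one F4, and Bu4NF buffered with AcOH gives 11. The acyl donor is then non-enolizable in practice and carries no free alkoxide, and the two bond formations can be optimized separately.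

**Step 2.**
- What may go wrong: aminomethylenation at the acetyl methyl instead of the benzylic methylene, O-methylation of the strongly acidic enol by the acetal, or deacylation of the tricarbonyl by liberated methoxide.
- Fallback (sets out from 1, returns at 5): 1 is C-acylated under the conditions of step 1 with commercial (E)-3-ethoxyacryloyl chloride to the ethoxymethylene tricarbonyl ethyl (4E)-2-acetyl-5-ethoxy-3-oxopent-4-enoate F5. Its enol oxygen displaces ethoxide on brief treatment with CF3CO2H to give the pyranone ethyl 2-methyl-4-oxo-4H-pyran-3-carboxylate F6. Bromine followed by Et3N (addition–elimination at the enol-ether double bond) gives the bromide ethyl 5-bromo-2-methyl-4-oxo-4H-pyran-3-carboxylate F7, and Suzuki–Miyaura coupling with 4-methoxyphenylboronic acid (Pd(PPh3)4, K3PO4, dioxane, 80 °C) gives 5. The ring CH and the aryl group are then placed by connectivity and not by a competition between two enolizable positions.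

**Step 5.**
- What may go wrong: partial epimerization of the α-acyloxy ketone through Lewis-acid-assisted enolization, or incomplete conversion of a chelating ketone.
- Fallback (sets out from 8, returns at 9): MeTi(OiPr)3, a non-basic methyl donor that adds to ketones but not to lactones, converts 8 into the tertiary alcohol (5R)-5-(2-hydroxypropan-2-yl)dihydrofuran-2(3H)-one F8. Syn-dehydration with the Burgess reagent toward one of the six methyl hydrogens gives 9; elimination toward the ring would create an enol ester and should be disfavoured.

**Step 4.**
- What may go wrong: a second addition of the Grignard reagent to the ketone formed, attack on the lactone, or loss of configuration through a ketene if the acyl chloride meets base before it is acylated.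
- Fallback (sets out from 7, returns at 8): 7 is treated with MeNH(OMe)·HCl and pyridine to give the Weinreb amide (2R)-N-methoxy-N-methyl-5-oxotetrahydrofuran-2-carboxamide F9, and MeMgBr (1.1 equiv, THF, −78 → 0 °C) gives 8 on acidic work-up, the chelated tetrahedral intermediate preventing over-addition.

## Further compounds

F1 | step 6 | (4R)-4-hydroxy-N-methoxy-N,5-dimethylhex-5-enamide | CON(C)C(=O)CC[C@@H](O)C(C)=C
F2 | step 6 | (4R)-4-[(tert-butyldimethylsilyl)oxy]-N-methoxy-N,5-dimethylhex-5-enamide | CON(C)C(=O)CC[C@@H](O[Si](C)(C)C(C)(C)C)C(C)=C
F3 | step 6 | ethyl 2-{(5R)-5-[(tert-butyldimethylsilyl)oxy]-6-methyl-2-oxohept-6-en-1-yl}-5-(4-methoxyphenyl)-4-oxo-4H-pyran-3-carboxylate | CCOC(=O)c1c(CC(=O)CC[C@@H](O[Si](C)(C)C(C)(C)C)C(C)=C)occ(-c2ccc(OC)cc2)c1=O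
F4 | step 6 | 6-{(2R)-2-[(tert-butyldimethylsilyl)oxy]-3-methylbut-3-en-1-yl}-5,7-dihydroxy-3-(4-methoxyphenyl)-4H-chromen-4-one | C=C(C)[C@H](O[Si](C)(C)C(C)(C)C)Cc1c(O)cc2occ(-c3ccc(OC)cc3)c(=O)c2c1O
F5 | step 2 | ethyl (4E)-2-acetyl-5-ethoxy-3-oxopent-4-enoate | CCO/C=C/C(=O)C(C(C)=O)C(=O)OCC
F6 | step 2 | ethyl 2-methyl-4-oxo-4H-pyran-3-carboxylate | CCOC(=O)c1c(C)occc1=O
F7 | step 2 | ethyl 5-bromo-2-methyl-4-oxo-4H-pyran-3-carboxylate | CCOC(=O)c1c(C)occ(Br)c1=O
F8 | step 5 | (5R)-5-(2-hydroxypropan-2-yl)dihydrofuran-2(3H)-one | CC(C)(O)[C@H]1CCC(=O)O1
F9 | step 4 | (2R)-N-methoxy-N-methyl-5-oxotetrahydrofuran-2-carboxamide | CON(C)C(=O)[C@H]1CCC(=O)O1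
A1 | alternative 1 | 6-[(2E)-4-hydroxy-3-methylbut-2-en-1-yl]-5,7-bis(methoxymethoxy)-3-(4-methoxyphenyl)-4H-chromen-4-one | OC/C(C)=C/Cc1c(OCOC)cc2occ(-c3ccc(OC)cc3)c(=O)c2c1OCOC
A2 | alternative 1 | 6-{[(2R,3R)-3-(hydroxymethyl)-3-methyloxiran-2-yl]methyl}-5,7-bis(methoxymethoxy)-3-(4-methoxyphenyl)-4H-chromen-4-one | OC[C@@]1(C)O[C@@H]1Cc1c(OCOC)cc2occ(-c3ccc(OC)cc3)c(=O)c2c1OCOC
A3 | alternative 2 | methyl (8E)-9-(4-methoxyphenyl)-3,5,7-trioxonon-8-enoate | COC(=O)CC(=O)CC(=O)CC(=O)/C=C/c1ccc(OC)cc1
A4 | alternative 2 | (E)-2',4',6'-trihydroxy-4-methoxychalcone | COc1ccc(/C=C/C(=O)c2c(O)cc(O)cc2O)cc1
A5 | alternative 3 | (Z)-3-{4-[(2R)-2-[(tert-butyldimethylsilyl)oxy]-3-methylbut-3-en-1-yl]-3,5-bis(methoxymethoxy)phenoxy}-2-(4-methoxyphenyl)acrylic acid | C=C(C)[C@H](O[Si](C)(C)C(C)(C)C)Cc1c(OCOC)cc(O/C=C(\C(=O)O)c2ccc(OC)cc2)cc1OCOC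
A6 | alternative 3 | 6-{(2R)-2-[(tert-butyldimethylsilyl)oxy]-3-methylbut-3-en-1-yl}-5,7-bis(methoxymethoxy)-3-(4-methoxyphenyl)-4H-chromen-4-one | C=C(C)[C@H](O[Si](C)(C)C(C)(C)C)Cc1c(OCOC)cc2occ(-c3ccc(OC)cc3)c(=O)c2c1OCOC
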